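# Dicitrinone G (17): synthesis proposal built on a redox-neutral union of an aldehyde and an isochroman

## The problem

Dicitrinone G (17) is an unsymmetrical methylene-bridged dimer. C7 of a decarboxycitrinin-type quinone methide (left half, a 3,4-dihydro-8H-isochromen-8-one) is linked through one CH2 group to C7' of a 6',8'-dihydroxyisochroman-1'-one (right half). Both halves have the same carbon skeleton, the same fully substituted carbocycle and the same trans-(3R,4S) dimethyl diad. They differ only in the oxidation level of C1 (CH= of a vinylogous ester versus C=O of a lactone), so one skeleton must be made twice and the symmetry then broken in oxidation state alone. The two pairs of stereocentres are separated by both carbocycles and the bridge and cannot control one another. Within each pair, the trans ring arrangement corresponds to the threo open-chain alcohol, which the anti opening of a chiral trans-epoxide does not deliver, so one centre must be inverted. C4 sits on C4a, which is meta to both ring oxygens and cannot be reached by electrophilic substitution, whereas C8a (bearing C1) and C7 (bearing the bridge) are ortho/para to O6 and O8. The quinone methide is electrophilic at C1 (water, amines, phenols and hydride add there); together with four free hydroxyl groups, the lactone and a bridge bond that can exchange partners by retro-Michael cleavage, it forbids strongly basic, nucleophilic or reducing conditions late in the route.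

The feature the plan uses is that the left half is the isochroman skeleton minus one hydride. C1 is bonded to O2 and to C8a, para to O6 and ortho to O8, so the C1–H of isochroman 13 is a very good hydride donor. A bridge carbon held at the aldehyde level between C7' (flanked by O6'/O8') and C7 (flanked by O6/O8) gives a strongly stabilised cation that accepts hydride, and C7 and C7' are the only unsubstituted ring carbons. Hence 17 equals aldehyde 11 plus isochroman 13 minus water, with no net change of oxidation state.

## Retrosynthesis

**17 ⇒ 11 + 13.** The first cut is the C7–CH2 bond on the quinone methide side. The bridge carbon stays on the lactone half as the formyl group of aldehyde 11, and the left half is written one hydride richer, as isochroman 13. Against the cut of both bridge bonds to formaldehyde, this fixes the electrophilic carbon on the less nucleophilic partner and lets the isochroman C1–H pay for the reduction of the bridge, so the quinone methide appears only in the product. Against the reverse placement (aldehyde on the isochroman), the aldehyde sits on the electron-poorer ring and the nucleophile is the electron-richer one. The precursors are two bicyclic C13 and C12 compounds with two stereocentres each. The forward reaction must form the C7–C bond (through carbinol 14) and then move hydride from C1 of an isochroman unit to the bridge cation. Free 13 that donates hydride becomes decarboxycitrinin 15, which re-enters as a C7 nucleophile, and the reduced dimer 16 is the second hydride carrier.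

**11 ⇒ 10 and 13 ⇒ 10.** Both partners come from one compound, lactone 10. In 11 the C7–CHO bond is cut (formylation at the only free ring carbon, ortho to both hydroxyl groups). In 13 the carbonyl oxygen at C1 is removed: reduction to the ring-opened tetraol 12 and reclosure of C1–O2 through the para-hydroxybenzyl cation. The divergence costs one step per partner, and no protecting group is carried past 10.

**10 ⇒ 9.** The two O–CH3 bonds are cut. Methyl ethers are needed only for the organometallic steps and fall in one operation.

**9 ⇒ 8.** The C3–O2 bond is cut as an alkyl–oxygen bond, to be made by SN2 with inversion. The neighbouring acyl–oxygen cut would need the threo alcohol and hence a separate two-step inversion. With the alkyl–oxygen cut the ring closure itself corrects the erythro diad of 8 to the trans ring.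

**8 ⇒ 6 ⇒ 5.** The C8a–CO2H bond is cut to the aryllithium 7 from bromide 6, and C8a–Br to electrophilic bromination of 5. C8a is para to one methoxy group, so the halogen goes there rather than between the two methoxy groups.

**5 ⇒ 2 + 3.** The C4–C4a bond is cut. C4a is meta to both oxygens and can only be a nucleophile generated from a halide (Grignard reagent 4). The C2-symmetric epoxide 3 brings both stereocentres in one purchased reagent, and its two carbons are equivalent, so there is no regiochemical issue.

**2 ⇒ 1.** The C5 methyl group is the deoxygenated formyl group of commercial aldehyde 1, which already has bromine at the future C4a.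

## Roads not taken

Alternative 1: (the most obvious) Cut both bridge bonds to formaldehyde and join lactone 10 with decarboxycitrinin 15. The forward key step is hydroxymethylation of 10 to A1, ortho-quinone methide formation and Michael addition of 15 (or a one-pot Knoevenagel–Michael reaction). The chosen plan is better for three reasons.
- 15 must be made and handled as an isolated electrophilic quinone methide: one more step (oxidation of 13, or reduction and deprotection of 9).
- With an alcohol-level C1 unit the roles are not fixed. 15 is the better nucleophile toward formaldehyde, and its 7-methylene derivative is captured by a second 15 to give homodimer A2. Avoiding this needs a preformed leaving group on 10 and thermal or basic conditions, under which such adducts can exchange partners by retro-Michael cleavage.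
- It needs four operations after 10 instead of three.

Alternative 2: Install the bridge first and build both halves two-directionally to the C2-symmetric bis-lactone A3. The forward key step is a desymmetrising reduction of one lactone carbonyl of A3 to the lactol level, then deprotection. The chosen plan is better because the two lactones of A3 are insulated by the sp3 bridge, unconjugated and far apart. The first reduction does not slow the second, so the differentiation is statistical. Every earlier reaction must also work twice on a more hindered substrate, and the step count is not lower. In the chosen plan the oxidation-state difference is built into the two partners.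

Alternative 3: Cut C4–C4a and C3–O2 in both halves to an alkyne. The forward key step is a double carboxylate-directed C–H activation/oxidative annulation of bis-acid A4 with 2-butyne to bis-isocoumarin A5, followed by enantioselective hydrogenation of both C3=C4 bonds. The chosen plan is better because hydrogenation adds both hydrogens to one face of C3=C4 and can only give the cis-3,4-dimethyl arrangement, whereas the target is trans. C–H activation would also have to occur at the C–H flanked by the C5 methyl group, against peri strain in the planar isocoumarin, and the symmetric product would still need the desymmetrisation of Alternative 2. The trans-epoxide plus one inversion gives the trans diad stereospecifically.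

Key step: step 9

Assumption: 2-bromo-4,6-dimethoxybenzaldehyde (1) and (2S,3S)-2,3-dimethyloxirane (3) are taken as catalogue compounds, and 17 is written as the 8-oxo-6-hydroxy tautomer of the given SMILES, which interconverts freely with the 6-oxo-8-hydroxy form.

## Route

Step 1
Reactants: 1 2-bromo-4,6-dimethoxybenzaldehyde
Product: 2 1-bromo-3,5-dimethoxy-2-methylbenzene
Conditions: Et3SiH (2.5 equiv), TFA, CH2Cl2, 0 °C → rt
Reagents that add atoms: none
Why: Ionic hydrogenation of an electron-rich aryl aldehyde: protonation, hydride transfer, ionisation to the ortho/para-dimethoxybenzyl cation and a second hydride transfer give the methyl group; aryl bromide and ethers are inert.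

Step 2
Reactants: 2 1-bromo-3,5-dimethoxy-2-methylbenzene; 3 (2S,3S)-2,3-dimethyloxirane
Product: 5 (2S,3S)-3-(3,5-dimethoxy-2-methylphenyl)butan-2-ol, via aryl Grignard reagent 4 (not isolated)
Conditions: Mg, THF, 60 °C; then CuI (10 mol%), 3 (1.5 equiv), THF, −30 → 0 °C; H2O
Reagents that add atoms: none
Why: Copper-catalysed SN2 opening of the C2-symmetric trans-epoxide by the aryl Grignard reagent; the attacked carbon (future C4) is inverted and the carbinol carbon is untouched, so the erythro (2S,3S) alcohol should form as a single stereoisomer.

Step 3
Reactants: 5 (2S,3S)-3-(3,5-dimethoxy-2-methylphenyl)butan-2-ol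
Product: 6 (2S,3S)-3-(2-bromo-3,5-dimethoxy-6-methylphenyl)butan-2-ol
Conditions: NBS (1.05 equiv), MeCN, 0 °C, dark
Reagents that add atoms: N-bromosuccinimide O=C1CCC(=O)N1Br
Why: Electrophilic aromatic bromination; the ring carbon next to the side chain is para to one methoxy group and should react in preference to the carbon flanked by two methoxy groups, as in brominations of 5-alkylresorcinol dimethyl ethers; the stereocentres are not involved.

Step 4
Reactants: 6 (2S,3S)-3-(2-bromo-3,5-dimethoxy-6-methylphenyl)butan-2-ol
Product: 8 2-[(2S,3S)-3-hydroxybutan-2-yl]-4,6-dimethoxy-3-methylbenzoic acid, via dilithiated alkoxide 7 (not isolated)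
Conditions: t-BuLi (3.1 equiv), THF, −78 °C; CO2, −78 → 0 °C; cold 1 M HCl (pH 3), extraction at 0 °C, used at once
Reagents that add atoms: carbon dioxide O=C=O
Why: Deprotonation of the alcohol, bromine–lithium exchange and carboxylation of the aryllithium; the acid is kept cold and not stored because acid-catalysed lactonisation through the acyl carbon would close the ring with retention at the carbinol carbon.

Step 5
Reactants: 8 2-[(2S,3S)-3-hydroxybutan-2-yl]-4,6-dimethoxy-3-methylbenzoic acid
Product: 9 (3R,4S)-6,8-dimethoxy-3,4,5-trimethylisochroman-1-one
Conditions: PPh3 (1.5 equiv), DIAD (1.5 equiv), THF, 0 °C → rt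
Reagents that add atoms: none
Why: Intramolecular Mitsunobu esterification: the carboxylate displaces the oxyphosphonium group in a 6-exo-tet SN2 step, so the carbinol carbon is inverted (S to R) and the erythro acid gives the trans-3,4-dimethyl lactone; C4 is not touched.

Step 6
Reactants: 9 (3R,4S)-6,8-dimethoxy-3,4,5-trimethylisochroman-1-one
Product: 10 (3R,4S)-6,8-dihydroxy-3,4,5-trimethylisochroman-1-one
Conditions: BBr3 (4 equiv), CH2Cl2, −78 °C → rt; H2O
Reagents that add atoms: none
Why: Lewis-acid cleavage of both aryl methyl ethers (the one peri to the carbonyl first); δ-lactone and stereocentres are stable to BBr3 at or below room temperature, as in demethylations of methoxy-3,4-dihydroisocoumarins.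

Step 7
Reactants: 10 (3R,4S)-6,8-dihydroxy-3,4,5-trimethylisochroman-1-one
Product: 11 (3R,4S)-6,8-dihydroxy-3,4,5-trimethyl-1-oxoisochromane-7-carbaldehyde
Conditions: Cl2CHOMe (1.5 equiv), TiCl4 (3 equiv), CH2Cl2, 0 °C; 1 M HCl
Reagents that add atoms: dichloromethyl methyl ether COC(Cl)Cl; water O
Why: Rieche formylation of the titanium phenoxide; C7 is the only unsubstituted ring carbon and is ortho to both hydroxyl groups, so no regiochemical choice exists, and hydrolysis of the α-chloro ether on work-up gives the aldehyde.

Step 8
Reactants: 10 (3R,4S)-6,8-dihydroxy-3,4,5-trimethylisochroman-1-one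
Product: 13 (3R,4S)-3,4,5-trimethylisochromane-6,8-diol, via ring-opened tetraol 12 (not isolated)
Conditions: LiAlH4 (4 equiv), THF, 0 °C → rt; then into cold 1 M HCl, rt
Reagents that add atoms: none
Why: Hydride reduction of the lactone to the hydroxymethyl tetraol; on acidification the 2,4-dihydroxybenzyl alcohol ionises to the para-quinone methide/benzyl cation and the C3 hydroxyl closes the six-membered ether. The C3–O bond is never broken, so both stereocentres are retained.

Step 9
Reactants: 11 (3R,4S)-6,8-dihydroxy-3,4,5-trimethyl-1-oxoisochromane-7-carbaldehyde; 13 (3R,4S)-3,4,5-trimethylisochromane-6,8-diol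
Product: 17 dicitrinone G, via diarylmethanol 14 (not isolated), via decarboxycitrinin 15 (not isolated), via lactone–isochroman dimer 16 (not isolated)
Conditions: TFA (5 equiv), HFIP/CH2Cl2 (1:1, 0.02 M), 13 (1.0 equiv) added slowly at 0 °C, then 40 °C, Ar
Reagents that add atoms: none
Why: Proposed new method: a redox-neutral reductive Friedel–Crafts union in which the isochroman is its own hydride donor; the closest known reaction types are the three-component reductive alkylation of cyclic 1,3-diones with aldehydes and a Hantzsch ester, reductive Friedel–Crafts benzylation with aldehyde and silane, and acid-promoted hydride transfer from benzylic ether C–H bonds to carbenium ions and alkylidene 1,3-dicarbonyls. Protonated 11 is attacked by C7 of 13, the only free ring carbon, to give carbinol 14, which ionises to a bis(2,6-dihydroxyaryl)methyl cation. Because this cation is flanked by four ortho oxygens, capture by a third hindered carbon nucleophile is slow and reversible, whereas hydride transfer from C1–H of an isochroman unit (α to O2, para to O6, ortho to O8) is irreversible and leaves, after loss of a proton, the CH2 bridge and a citrinin-type quinone methide. When free 13 is the donor, 16 and 15 result; 15 then condenses through its C7 with remaining 11, and the alkylidene cation so formed takes its hydride from the isochroman half of 16, so both channels converge on 17 and the 1:1 stoichiometry is redox-balanced (11 + 13 → 17 + H2O). The driving force is the exchange of a non-isolable bridge quinone methide or cation for an aromatic resorcinol ring plus the vinylogous-ester quinone methide. No ring is closed and no stereocentre is formed: C3, C4, C3' and C4' lie away from every cationic site and are carried through unchanged. The selectivities needed are hydride transfer over triarylmethane formation and over C1–C7 coupling of 15 with 13 (both reversible in TFA by retro-Friedel–Crafts cleavage, since they release stabilised cations), and single rather than double reduction of the bridge carbon, which slow addition of 13 to an excess of the aldehyde is meant to secure.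

## Compound list

1 | 2-bromo-4,6-dimethoxybenzaldehyde | COc1cc(Br)c(C=O)c(OC)c1 | starting material
2 | 1-bromo-3,5-dimethoxy-2-methylbenzene | COc1cc(Br)c(C)c(OC)c1 | intermediate
3 | (2S,3S)-2,3-dimethyloxirane | C[C@@H]1O[C@H]1C | starting material
4 | (3,5-dimethoxy-2-methylphenyl)magnesium bromide (not isolated) | COc1cc(OC)c(C)c([Mg]Br)c1 | intermediate
5 | (2S,3S)-3-(3,5-dimethoxy-2-methylphenyl)butan-2-ol | C[C@H](O)[C@@H](C)c1cc(OC)cc(OC)c1C | intermediate
6 | (2S,3S)-3-(2-bromo-3,5-dimethoxy-6-methylphenyl)butan-2-ol | C[C@H](O)[C@@H](C)c1c(Br)c(OC)cc(OC)c1C | intermediate
7 | lithium (2S,3S)-3-(2-lithio-3,5-dimethoxy-6-methylphenyl)butan-2-olate (not isolated) | C[C@H](O[Li])[C@@H](C)c1c([Li])c(OC)cc(OC)c1C | intermediate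
8 | 2-[(2S,3S)-3-hydroxybutan-2-yl]-4,6-dimethoxy-3-methylbenzoic acid | C[C@H](O)[C@@H](C)c1c(C(=O)O)c(OC)cc(OC)c1C | intermediate
9 | (3R,4S)-6,8-dimethoxy-3,4,5-trimethylisochroman-1-one | C[C@H]1OC(=O)c2c(OC)cc(OC)c(C)c2[C@@H]1C | intermediate
10 | (3R,4S)-6,8-dihydroxy-3,4,5-trimethylisochroman-1-one | C[C@H]1OC(=O)c2c(O)cc(O)c(C)c2[C@@H]1C | intermediate
11 | (3R,4S)-6,8-dihydroxy-3,4,5-trimethyl-1-oxoisochromane-7-carbaldehyde | C[C@H]1OC(=O)c2c(O)c(C=O)c(O)c(C)c2[C@@H]1C | intermediate
12 | 5-[(2S,3R)-3-hydroxybutan-2-yl]-6-(hydroxymethyl)-4-methylbenzene-1,3-diol (not isolated) | C[C@@H](O)[C@@H](C)c1c(CO)c(O)cc(O)c1C | intermediate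
13 | (3R,4S)-3,4,5-trimethylisochromane-6,8-diol | C[C@H]1OCc2c(O)cc(O)c(C)c2[C@@H]1C | intermediate
14 | (3R,4S)-7-{[(3R,4S)-6,8-dihydroxy-3,4,5-trimethylisochroman-7-yl](hydroxy)methyl}-6,8-dihydroxy-3,4,5-trimethylisochroman-1-one, both carbinol epimers (not isolated) | C[C@H]1OC(=O)c2c(O)c(C(O)c3c(O)c4CO[C@H](C)[C@@H](C)c4c(C)c3O)c(O)c(C)c2[C@@H]1C | intermediate
15 | decarboxycitrinin, (3R,4S)-6-hydroxy-3,4,5-trimethyl-3,4-dihydro-8H-isochromen-8-one (not isolated) | CC1=C2C(=CO[C@H](C)[C@H]2C)C(=O)C=C1O | intermediate
16 | (3R,4S)-7-{[(3R,4S)-6,8-dihydroxy-3,4,5-trimethylisochroman-7-yl]methyl}-6,8-dihydroxy-3,4,5-trimethylisochroman-1-one (not isolated) | C[C@H]1OC(=O)c2c(O)c(Cc3c(O)c4CO[C@H](C)[C@@H](C)c4c(C)c3O)c(O)c(C)c2[C@@H]1C | intermediate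
17 | dicitrinone G, (3R,4S)-6,8-dihydroxy-7-{[(3R,4S)-6-hydroxy-3,4,5-trimethyl-8-oxo-3,4-dihydro-8H-isochromen-7-yl]methyl}-3,4,5-trimethylisochroman-1-one | CC1=C2C(=CO[C@H](C)[C@H]2C)C(=O)C(Cc2c(O)c(C)c3c(c2O)C(=O)O[C@H](C)[C@H]3C)=C1O | target

## Step count and least certain steps

Total steps: 9. Longest linear sequence: 8 (steps 1–6, then step 7 or step 8, then step 9).

**Step 9 (key step, proposed new method).** Hydride transfer from the isochroman C1–H may be too slow for the stabilised bridge cation. The material would then rest in reversible C–C adducts. Alternatively, the bridge carbon could be reduced twice (to a C7' methyl group) while quinone methide accumulates, or 13 could oligomerise through acid ionisation of its benzylic ether. Fallback with known chemistry, setting out from 11 and 13: reductive Friedel–Crafts alkylation with an external hydride (Et3SiH, TFA, CH2Cl2, 0 °C, 13 in slight excess) gives the lactone–isochroman dimer 16, which is then isolated. DDQ (1.0 equiv, dioxane, 10 °C) removes hydride from C1 of the electron-rich isochroman half only, since the lactone half is acyl-deactivated and has no ether C–H. This dehydrogenation of a para-hydroxybenzyl ether to a quinone methide returns the route at 17. No compound outside the list is made.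

**Step 8.** Phenoxide-assisted loss of the benzylic oxygen during the hydride reduction could lead to over-reduction (methyl at C8a), or the hydroxybenzyl alcohol could self-condense before ring closure. The fallback sets out from 9, where no phenoxide is present. LiAlH4 reduction gives the diol (2R,3S)-3-[2-(hydroxymethyl)-3,5-dimethoxy-6-methylphenyl]butan-2-ol F1. Catalytic TsOH in CH2Cl2 closes the ether through the 2,4-dimethoxybenzyl cation to (3R,4S)-6,8-dimethoxy-3,4,5-trimethylisochromane F2. O-demethylation (BBr3, −78 → 0 °C; any benzylic C1–O cleavage recloses on aqueous work-up) comes back at 13.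

**Step 5.** Ring closure with retention would erode the trans/cis ratio at C3. It could arise from acyl-type lactonisation of 8 before the Mitsunobu reagents act, or from aryl participation at the oxyphosphonium stage. The fallback sets out from 5 and separates inversion from ring closure. Intermolecular Mitsunobu reaction with 4-nitrobenzoic acid gives (2R,3S)-3-(3,5-dimethoxy-2-methylphenyl)butan-2-yl 4-nitrobenzoate F3. Methanolysis (K2CO3, MeOH) gives the threo alcohol (2R,3S)-3-(3,5-dimethoxy-2-methylphenyl)butan-2-ol F4. Bromination as in step 3 gives (2R,3S)-3-(2-bromo-3,5-dimethoxy-6-methylphenyl)butan-2-ol F5. Bromine–lithium exchange, carboxylation and acidification then close the lactone through the acyl carbon with retention, which comes back at 9.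

**Step 7.** Electrophilic attack at C7 may be incomplete, because it is flanked by two hydroxyl groups on a lactone-deactivated ring, or reaction may be diverted to oxygen. The fallback sets out from 10 and replaces the aldehyde-level carbon by an amine-level one. Aminomethylation with Eschenmoser's salt (CH2Cl2/MeCN, rt) gives the Mannich base (3R,4S)-7-[(dimethylamino)methyl]-6,8-dihydroxy-3,4,5-trimethylisochroman-1-one F6. Heating F6 with 13 (toluene, 100 °C) generates the ortho-quinone methide of the lactone half, which alkylates C7 of 13 to give 16. DDQ as in the fallback for step 9 comes back at 17.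

## Further compounds

F0 | step 9 | none | none
F1 | step 8 | (2R,3S)-3-[2-(hydroxymethyl)-3,5-dimethoxy-6-methylphenyl]butan-2-ol | C[C@@H](O)[C@@H](C)c1c(CO)c(OC)cc(OC)c1C
F2 | step 8 | (3R,4S)-6,8-dimethoxy-3,4,5-trimethylisochromane | C[C@H]1OCc2c(OC)cc(OC)c(C)c2[C@@H]1C
F3 | step 5 | (2R,3S)-3-(3,5-dimethoxy-2-methylphenyl)butan-2-yl 4-nitrobenzoate | C[C@@H](OC(=O)c1ccc(cc1)[N+](=O)[O-])[C@@H](C)c1cc(OC)cc(OC)c1C
F4 | step 5 | (2R,3S)-3-(3,5-dimethoxy-2-methylphenyl)butan-2-ol | C[C@@H](O)[C@@H](C)c1cc(OC)cc(OC)c1C
F5 | step 5 | (2R,3S)-3-(2-bromo-3,5-dimethoxy-6-methylphenyl)butan-2-ol | C[C@@H](O)[C@@H](C)c1c(Br)c(OC)cc(OC)c1C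
F6 | step 7 | (3R,4S)-7-[(dimethylamino)methyl]-6,8-dihydroxy-3,4,5-trimethylisochroman-1-one | C[C@H]1OC(=O)c2c(O)c(CN(C)C)c(O)c(C)c2[C@@H]1C
A1 | alternative 1 | (3R,4S)-6,8-dihydroxy-7-(hydroxymethyl)-3,4,5-trimethylisochroman-1-one | C[C@H]1OC(=O)c2c(O)c(CO)c(O)c(C)c2[C@@H]1C
A2 | alternative 1 | 7,7'-methylenebis(decarboxycitrinin) | CC1=C2C(=CO[C@H](C)[C@H]2C)C(=O)C(CC2=C(O)C(C)=C3[C@H](C)[C@@H](C)OC=C3C2=O)=C1O
A3 | alternative 2 | bis[(3R,4S)-6,8-dimethoxy-3,4,5-trimethyl-1-oxoisochroman-7-yl]methane | C[C@H]1OC(=O)c2c(OC)c(Cc3c(OC)c(C)c4c(c3OC)C(=O)O[C@H](C)[C@H]4C)c(OC)c(C)c2[C@@H]1C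
A4 | alternative 3 | 3,3'-methylenebis(2,4-dimethoxy-5-methylbenzoic acid) | COc1c(Cc2c(OC)c(C)cc(C(=O)O)c2OC)c(OC)c(C)cc1C(=O)O
A5 | alternative 3 | bis(6,8-dimethoxy-3,4,5-trimethyl-1-oxo-1H-isochromen-7-yl)methane | CC1=C(C)c2c(C)c(OC)c(Cc3c(OC)c(C)c4c(c3OC)C(=O)OC(C)=C4C)c(OC)c2C(=O)O1
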